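Numbering (guaiane, used for all intermediates): ring A = C1–C5 (CH3 on C4); ring B = C1, C5–C10 (C1=C10, CH3 on C10, carbinol carbon C11 on C7, ester O on C8).
Cuts, in retrosynthetic order: O8–acyl; C10–CH3; C3=C4 (ring A, metathesis); C1–C2 and C4–C5 together; C1=C5 (ring B, metathesis); C10–C1; both C11–CH3 bonds; C6–C7.
Enabling feature: ring A is joined to ring B through C1 and C5 only. These two atoms are the α- and β-carbons of a ring B enone with its carbonyl at C10, so C4 can enter as a nucleophile and C2 as an electrophile in one flask.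
Forward order: C5–C11 chain from 3-hydroxyglutarate, then ring B, then the three-component coupling, then ring A, then C1=C10 with its methyl, then C4–H, then the coumarate.
Stereochemistry: C8 comes from a lipase desymmetrisation, C7 from chelate-controlled anti allylation next to C8, C5 from a chiral copper catalyst, and C4 from hydrogenation of ring A on the face of H5. The centres at C1 and at the C10 carbinol are transient.

Key step: step 13

Assumption: one enantiomer of the ferrocenyl diphosphine sends the alkenyl group to the Re face of C5; both antipodes are commercial, and a test run settles the choice.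

Step 1
Reactants: 1 diethyl 3-hydroxyglutarate
Product: 2 (3S)-5-ethoxy-3-hydroxy-5-oxopentanoic acid (monoethyl (S)-3-hydroxyglutarate)
Conditions: immobilised Candida antarctica lipase B, phosphate buffer pH 7, 30 °C
Reagents that add atoms: water, SMILES O
Why: Enzymatic desymmetrisation of a prochiral diester, in which the lipase hydrolyses only the pro-R ethoxycarbonylmethyl arm, so the carbinol carbon (C8) becomes S and the two arms (C9–C10 acid, C7–C11 ester) are told apart.

Step 2
Reactants: 2 monoethyl (S)-3-hydroxyglutarate
Product: 3 ethyl (3S)-3,5-dihydroxypentanoate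
Conditions: BH3·SMe2, THF, 0 °C to rt; then H2O
Reagents that add atoms: none
Why: Chemoselective borane reduction, since the free acid is reduced through its acyloxyborane far faster than the ethyl ester and C8 is not touched.

Step 3
Reactants: 3 ethyl (3S)-3,5-dihydroxypentanoate
Product: 4 ethyl (3S)-5-(tert-butyldiphenylsilyloxy)-3-hydroxypentanoate
Conditions: TBDPSCl, imidazole, CH2Cl2, 0 °C
Reagents that add atoms: tert-butyldiphenylsilyl chloride, SMILES CC(C)(C)[Si](Cl)(c1ccccc1)c1ccccc1
Why: Selective silylation, because the bulky chlorosilane reacts only at the primary C10 hydroxyl, which stops lactonisation and leaves the C8 hydroxyl free for chelation in the next step.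

Step 4
Reactants: 4 ethyl (3S)-5-(tert-butyldiphenylsilyloxy)-3-hydroxypentanoate; 5 allyl bromide
Product: 7 ethyl (2S,3S)-2-allyl-5-(tert-butyldiphenylsilyloxy)-3-hydroxypentanoate (anti), via dilithium alkoxide enolate 6 (not isolated)
Conditions: LiN(i-Pr)2 (2.3 equiv), THF, −78 to −20 °C; then 5, DMPU, −78 to −10 °C; H2O
Reagents that add atoms: none
Why: Fráter–Seebach alkylation, in which lithium ties alkoxide and enolate oxygen into a six-membered chelate whose C9 chain covers one face, so allyl bromide enters from the other face, forms C6–C7 and sets C7 as S (anti to O8).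

Step 5
Reactants: 7 anti allyl hydroxy ester
Product: 8 (3S,4S)-1-(tert-butyldiphenylsilyloxy)-4-(2-hydroxypropan-2-yl)hept-6-en-3-ol
Conditions: MeMgBr (4 equiv), Et2O–THF, 0 °C to rt
Reagents that add atoms: methylmagnesium bromide, SMILES C[Mg]Br
Why: Double Grignard addition to the ester builds the C11 carbinol with both methyl groups, the excess reagent covers the free hydroxyl, and silyl ether, alkene and both stereocentres are inert.

Step 6
Reactants: 8 1,3-diol
Product: 9 (5S,6S)-5-allyl-6-[2-(tert-butyldiphenylsilyloxy)ethyl]-2,2,4,4-tetramethyl-1,3-dioxane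
Conditions: 2-methoxypropene, PPTS (cat.), CH2Cl2, 0 °C to rt
Reagents that add atoms: 2-methoxypropene, SMILES COC(C)=C
Why: Acetonide formation with an enol ether is effectively irreversible and therefore also captures the tertiary O11, giving a dioxane with C6 and C9 trans-diequatorial and no change at C7 or C8.

Step 7
Reactants: 9 silyl ether acetonide
Product: 10 2-[(4S,5S)-5-allyl-2,2,6,6-tetramethyl-1,3-dioxan-4-yl]ethanol
Conditions: TBAF, THF, rt
Reagents that add atoms: none
Why: Fluoride desilylation is driven by the Si–F bond and leaves ketal and alkene untouched.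

Step 8
Reactants: 10 primary alcohol
Product: 11 2-[(4S,5S)-5-allyl-2,2,6,6-tetramethyl-1,3-dioxan-4-yl]acetaldehyde
Conditions: Dess–Martin periodinane, NaHCO3, CH2Cl2, 0 °C to rt
Reagents that add atoms: none
Why: Buffered Dess–Martin oxidation stops at the aldehyde and is neither basic nor acidic enough to eliminate the β-oxygen at C8 or to open the ketal.

Step 9
Reactants: 11 aldehyde
Product: 12 1-[(4S,5S)-5-allyl-2,2,6,6-tetramethyl-1,3-dioxan-4-yl]but-3-en-2-ol (both C10 epimers)
Conditions: CH2=CHMgBr, THF, −78 °C
Reagents that add atoms: vinylmagnesium bromide, SMILES C=C[Mg]Br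
Why: Grignard 1,2-addition forms C10–C1, and the new carbinol centre needs no control because it is oxidised in step 11.

Step 10
Reactants: 12 diene alcohol
Product: 13 (4aS,9aS)-2,2,4,4-tetramethyl-4,4a,5,8,9,9a-hexahydrocyclohepta[d][1,3]dioxin-8-ol (ring B allylic alcohol; both C10 epimers)
Conditions: second-generation Grubbs catalyst RuCl2(=CHPh)(PCy3)(H2IMes) (3 mol %), CH2Cl2 (5 mM), 40 °C
Reagents that add atoms: none
Why: Ring-closing metathesis of two monosubstituted alkenes closes ring B at C1=C5, helped by the gauche arrangement of the two chains on the dioxane and by loss of ethylene.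

Step 11
Reactants: 13 cycloheptenol
Product: 14 (4aS,9aS)-2,2,4,4-tetramethyl-4a,5,9,9a-tetrahydro-4H-cyclohepta[d][1,3]dioxin-8-one (ring B enone: C10=O; C1=C5; trans-fused 8,11-acetonide)
Conditions: Dess–Martin periodinane, NaHCO3, CH2Cl2, 0 °C to rt
Reagents that add atoms: none
Why: Dess–Martin oxidation merges both allylic alcohol epimers into one enone under conditions too mild for loss of the C8 oxygen.

Step 12
Reactants: 15 2-bromopropene
Product: 16 isopropenylmagnesium bromide (solution in Et2O)
Conditions: Mg turnings, Et2O, reflux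
Reagents that add atoms: magnesium, SMILES [Mg]
Why: Grignard formation is carried out in diethyl ether because strongly coordinating THF lowers the selectivity of diphosphine–copper catalysts.

Step 13
Reactants: 14 ring B enone acetonide; 16 isopropenylmagnesium bromide; 17 allyl iodide
Product: 19 (1S,5R,7S,8S)-1-allyl-5-isopropenyl ring B ketone 8,11-acetonide (allyl trans to isopropenyl), via bromomagnesium enolate 18 (not isolated)
Conditions: CuBr·SMe2 (5 mol %), 1-[2-(diphenylphosphino)ferrocenyl]ethyldicyclohexylphosphine (Josiphos, 6 mol %, the enantiomer that sets C5 as R), t-BuOMe, −75 °C, slow addition of 16 (1.3 equiv); then DMPU, 17 (5 equiv), −75 to 0 °C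
Reagents that add atoms: none
Why: The diphosphine-bound monovalent copper bromide is transmetallated by 16, binds the C1=C5 π bond, adds at C5 to a trivalent copper species and reductively eliminates, which forms C4–C5 and leaves enolate 18 with its double bond fixed between C1 and C10; DMPU then loosens the magnesium enolate so that it displaces iodide from 17 at C1 (SN2) and C1–C2 forms. The closest known chemistry is the copper/ferrocenyl-diphosphine-catalysed asymmetric conjugate addition of Grignard reagents to cycloalkenones with alkylative trapping of the magnesium enolate. The step closes no ring and only places the two alkenyl chains on neighbouring carbons for the metathesis of step 14. C5 is set by the catalyst, which must deliver the alkenyl group to the Re face (cis to C11) against the preference of the ring for axial attack trans to the equatorial C7 substituent, a preference that is only torsional because both dioxane bonds are equatorial and far from C5. C1 is set by approach of allyl iodide anti to the new isopropenyl group, and its configuration does not matter since C1 becomes sp2 in step 15. The step needs 1,4- over 1,2-addition and C1 over C9 alkylation: the first is secured by copper catalysis at low temperature, the second by an enolate that is born regiodefined and is consumed by a large excess of a fast electrophile before proton transfer to the C9 side, next to the C8 oxygen, can begin.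

Step 14
Reactants: 19 allyl isopropenyl ketone
Product: 20 (1S,5R,7S,8S)-tricyclic ketone (ring A cyclopentene with C3=C4 and CH3 on C4; trans-fused to ring B; C10=O; 8,11-acetonide)
Conditions: second-generation Grubbs catalyst (5 mol %), CH2Cl2, 40 °C
Reagents that add atoms: none
Why: Ring-closing metathesis of a monosubstituted with a 1,1-disubstituted alkene closes ring A as a trisubstituted cyclopentene at C3=C4, a closure open to either C1 epimer.

Step 15
Reactants: 20 tricyclic ketone
Product: 22 (5S,7S,8S)-C10 enol triflate with C1=C10 and C3=C4 (8,11-acetonide), via thermodynamic bromomagnesium enolate 21 (not isolated)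
Conditions: i-Pr2NMgBr (from i-Pr2NH and MeMgBr), Et2O–THF, 0 °C to rt; then PhNTf2, rt to 35 °C
Reagents that add atoms: N-phenylbis(trifluoromethanesulfonimide), SMILES O=S(=O)(N(c1ccccc1)S(=O)(=O)C(F)(F)F)C(F)(F)F
Why: Thermodynamic enolisation followed by O-triflation, in which the magnesium amide deprotonates reversibly so that the enolate settles on the tetrasubstituted C1=C10 isomer (exocyclic to ring A), while the C8–O bond, held equatorial by the trans-fused dioxane and thus near the nodal plane of any C9 enolate, is badly aligned for β-elimination.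

Step 16
Reactants: 22 enol triflate
Product: 23 (5S,7S,8S)-guaia-1(10),3-diene-8,11-diol acetonide
Conditions: MeMgBr, Fe(acac)3 (10 mol %), THF–NMP, −20 to 0 °C
Reagents that add atoms: methylmagnesium bromide, SMILES C[Mg]Br
Why: Iron-catalysed Kumada-type cross-coupling of an alkenyl triflate replaces the triflate by methyl with the double bond held at C1=C10, and a methyl group offers no β-hydride pathway.

Step 17
Reactants: 23 skipped diene
Product: 24 (4S,5S,7S,8S)-guai-1(10)-ene-8,11-diol acetonide
Conditions: H2 (1 atm), PtO2 (5 mol %), EtOAc, 0 °C, stopped after one equivalent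
Reagents that add atoms: none
Why: In this heterogeneous catalytic hydrogenation the trisubstituted C3=C4 bond adsorbs while the buried tetrasubstituted C1=C10 bond does not, and because ring A is nearly flat with C6 below and only H5 above, hydrogen arrives on the H5 face and sets C4 as S (methyl cis to C6).

Step 18
Reactants: 24 acetonide
Product: 25 (4S,5S,7S,8S)-guai-1(10)-ene-8,11-diol
Conditions: AcOH–THF–H2O (3:1:1), 35 °C
Reagents that add atoms: none
Why: Acid hydrolysis of the ketal is easy because the tetramethyl dioxane is strained by a syn-diaxial methyl pair, so conditions too weak to move the alkene or ionise the tertiary alcohol suffice.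

Step 19
Reactants: 26 p-coumaric acid
Product: 28 (E)-3-[4-(tert-butyldimethylsilyloxy)phenyl]prop-2-enoic acid, via bis-silyl derivative 27 (not isolated)
Conditions: TBSCl (2.3 equiv), imidazole, DMF, rt; then AcOH–THF–H2O, rt
Reagents that add atoms: tert-butyldimethylsilyl chloride, SMILES CC(C)(C)[Si](C)(C)Cl
Why: Exhaustive silylation followed by selective hydrolysis works because a silyl ester is far more labile than an aryl silyl ether, and the E alkene is unaffected.

Step 20
Reactants: 25 diol; 28 silyl-protected p-coumaric acid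
Product: 29 (4S,5S,7S,8S)-11-hydroxyguai-1(10)-en-8-yl (E)-3-[4-(tert-butyldimethylsilyloxy)phenyl]prop-2-enoate
Conditions: DCC, DMAP (cat.), CH2Cl2, 0 °C to rt
Reagents that add atoms: none
Why: Steglich esterification acylates the secondary C8 hydroxyl with retention, while the tertiary C11 hydroxyl is too hindered to react with the acylpyridinium ion.

Step 21
Reactants: 29 silyl-protected ester
Product: 30 CNP0403230.1, (4S,5S,7S,8S)-11-hydroxyguai-1(10)-en-8-yl (E)-p-coumarate
Conditions: TBAF, AcOH (1:1), THF, 0 °C
Reagents that add atoms: none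
Why: Buffered fluoride desilylation cleaves the aryl silyl ether within minutes, and the acetic acid keeps the medium from becoming basic enough to attack the cinnamate ester.

Compound list
1 | diethyl 3-hydroxyglutarate | CCOC(=O)CC(O)CC(=O)OCC | starting material
2 | (3S)-5-ethoxy-3-hydroxy-5-oxopentanoic acid | CCOC(=O)C[C@@H](O)CC(=O)O | intermediate
3 | ethyl (3S)-3,5-dihydroxypentanoate | CCOC(=O)C[C@@H](O)CCO | intermediate
4 | ethyl (3S)-5-(tert-butyldiphenylsilyloxy)-3-hydroxypentanoate | CCOC(=O)C[C@@H](O)CCO[Si](c1ccccc1)(c1ccccc1)C(C)(C)C | intermediate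
5 | allyl bromide | C=CCBr | starting material
6 | dilithium alkoxide enolate of 4 (enolate O cis to C8) | CCO/C(O[Li])=C/[C@@H](O[Li])CCO[Si](c1ccccc1)(c1ccccc1)C(C)(C)C | intermediate
7 | ethyl (2S,3S)-2-allyl-5-(tert-butyldiphenylsilyloxy)-3-hydroxypentanoate | C=CC[C@H](C(=O)OCC)[C@@H](O)CCO[Si](c1ccccc1)(c1ccccc1)C(C)(C)C | intermediate
8 | (3S,4S)-1-(tert-butyldiphenylsilyloxy)-4-(2-hydroxypropan-2-yl)hept-6-en-3-ol | C=CC[C@H](C(C)(C)O)[C@@H](O)CCO[Si](c1ccccc1)(c1ccccc1)C(C)(C)C | intermediate
9 | (5S,6S)-5-allyl-6-[2-(tert-butyldiphenylsilyloxy)ethyl]-2,2,4,4-tetramethyl-1,3-dioxane | C=CC[C@H]1[C@@H](OC(C)(C)OC1(C)C)CCO[Si](c2ccccc2)(c2ccccc2)C(C)(C)C | intermediate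
10 | 2-[(4S,5S)-5-allyl-2,2,6,6-tetramethyl-1,3-dioxan-4-yl]ethanol | C=CC[C@H]1[C@@H](OC(C)(C)OC1(C)C)CCO | intermediate
11 | 2-[(4S,5S)-5-allyl-2,2,6,6-tetramethyl-1,3-dioxan-4-yl]acetaldehyde | C=CC[C@H]1[C@@H](OC(C)(C)OC1(C)C)CC=O | intermediate
12 | 1-[(4S,5S)-5-allyl-2,2,6,6-tetramethyl-1,3-dioxan-4-yl]but-3-en-2-ol (both C10 epimers) | C=CC[C@H]1[C@@H](OC(C)(C)OC1(C)C)CC(O)C=C | intermediate
13 | (4aS,9aS)-2,2,4,4-tetramethyl-4,4a,5,8,9,9a-hexahydrocyclohepta[d][1,3]dioxin-8-ol (both C10 epimers) | OC1C=CC[C@H]2[C@@H](OC(C)(C)OC2(C)C)C1 | intermediate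
14 | (4aS,9aS)-2,2,4,4-tetramethyl-4a,5,9,9a-tetrahydro-4H-cyclohepta[d][1,3]dioxin-8-one | O=C1C=CC[C@H]2[C@@H](OC(C)(C)OC2(C)C)C1 | intermediate
15 | 2-bromopropene | CC(Br)=C | starting material
16 | isopropenylmagnesium bromide | CC(=C)[Mg]Br | intermediate
17 | allyl iodide | C=CCI | starting material
18 | bromomagnesium C1=C10 enolate carrying the 5-isopropenyl group | Br[Mg]OC1=C[C@H](C(C)=C)C[C@H]2[C@@H](OC(C)(C)OC2(C)C)C1 | intermediate
19 | (1S,5R,7S,8S)-1-allyl-5-isopropenyl ring B ketone 8,11-acetonide | O=C1[C@@H](CC=C)[C@H](C(C)=C)C[C@H]2[C@@H](OC(C)(C)OC2(C)C)C1 | intermediate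
20 | (1S,5R,7S,8S)-tricyclic ketone, C3=C4, C10=O, trans-fused rings A and B | O=C1[C@H]2CC=C(C)[C@@H]2C[C@H]3[C@@H](OC(C)(C)OC3(C)C)C1 | intermediate
21 | bromomagnesium enolate of 20 with C1=C10 | Br[Mg]OC1=C2CC=C(C)[C@@H]2C[C@H]3[C@@H](OC(C)(C)OC3(C)C)C1 | intermediate
22 | (5S,7S,8S)-C10 enol triflate, C1=C10 and C3=C4 | FC(F)(F)S(=O)(=O)OC1=C2CC=C(C)[C@@H]2C[C@H]3[C@@H](OC(C)(C)OC3(C)C)C1 | intermediate
23 | (5S,7S,8S)-guaia-1(10),3-diene-8,11-diol acetonide | CC1=C2CC=C(C)[C@@H]2C[C@H]3[C@@H](OC(C)(C)OC3(C)C)C1 | intermediate
24 | (4S,5S,7S,8S)-guai-1(10)-ene-8,11-diol acetonide | CC1=C2CC[C@H](C)[C@@H]2C[C@H]3[C@@H](OC(C)(C)OC3(C)C)C1 | intermediate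
25 | (4S,5S,7S,8S)-guai-1(10)-ene-8,11-diol | CC1=C2CC[C@H](C)[C@@H]2C[C@H](C(C)(C)O)[C@@H](O)C1 | intermediate
26 | p-coumaric acid | OC(=O)/C=C/c1ccc(O)cc1 | starting material
27 | tert-butyldimethylsilyl (E)-3-[4-(tert-butyldimethylsilyloxy)phenyl]prop-2-enoate | CC(C)(C)[Si](C)(C)OC(=O)/C=C/c1ccc(O[Si](C)(C)C(C)(C)C)cc1 | intermediate
28 | (E)-3-[4-(tert-butyldimethylsilyloxy)phenyl]prop-2-enoic acid | OC(=O)/C=C/c1ccc(O[Si](C)(C)C(C)(C)C)cc1 | intermediate
29 | (4S,5S,7S,8S)-11-hydroxyguai-1(10)-en-8-yl (E)-3-[4-(tert-butyldimethylsilyloxy)phenyl]prop-2-enoate | CC1=C2CC[C@H](C)[C@@H]2C[C@H](C(C)(C)O)[C@@H](OC(=O)/C=C/c2ccc(O[Si](C)(C)C(C)(C)C)cc2)C1 | intermediate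
30 | CNP0403230.1, (4S,5S,7S,8S)-11-hydroxyguai-1(10)-en-8-yl (E)-p-coumarate | CC1=C2CC[C@H](C)[C@@H]2C[C@H](C(C)(C)O)[C@@H](OC(=O)/C=C/c2ccc(O)cc2)C1 | target

Total steps: 21. Longest linear sequence: 19 (steps 1–11, 13–18, 20, 21).

Steps most likely to fail

Step 13. Facial control at C5 may be insufficient, because the catalyst works against the torsional preference of the ring for axial attack trans to C11. C-allylation of the magnesium enolate may also be slow enough for proton transfer to scramble the enolate.
- The fallback sets out from 14 and comes back at 23. It replaces face discrimination by stereospecific transfer from C10.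
- α-Iodination of 14 (I2, pyridine, CH2Cl2) gives the 1-iodo enone F1.
- Stille coupling with allyltributylstannane (Pd2(dba)3, AsPh3, CuI, NMP) gives the 1-allyl enone F2, so C1–C2 is made by cross-coupling.
- MeLi with CeCl3 adds to C10 from the face of the axial H8, and the alkoxide is acetylated in the flask with Ac2O to the tertiary allylic acetate F3, whose oxygen lies on the O8 face.
- The cuprate made from 16 and CuBr·SMe2 displaces the acetate in the anti SN2′ sense. This forms C4–C5 on the face cis to C11 and at the same time puts the C1=C10 bond and the C10 methyl in place, giving the triene F4.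
- Ring-closing metathesis of F4 with the second-generation Grubbs catalyst gives 23.

Step 15. Deprotonation at C9 may compete with C1 and lead to the wrong enol triflate regiochemistry. The time and temperature needed for equilibration may also allow loss of the C8 oxygen by β-elimination.
- The fallback sets out from 20 and comes back at 23, and it involves no enolate.
- MeMgBr with CeCl3 adds to the C10 ketone anti to the C1–C2 bond and gives the tertiary alcohol F5, whose hydroxyl is trans to H1.
- SOCl2 in pyridine at 0 °C then removes the anti-periplanar ring-fusion hydrogen through the chlorosulfite (anti E2, Zaitsev orientation) and gives 23.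

Step 17. The skipped diene may migrate into conjugation or be over-reduced on the metal surface, and discrimination between the two faces of ring A may be too small.
- The fallback sets out from 20 and comes back at 24. It moves the hydrogenation to a stage where C3=C4 is the only alkene.
- Equilibration of 20 at C1 with DBU in CH2Cl2 gives the cis-fused ketone F6, a cup-shaped bicycle with both ring B bonds on one face of ring A.
- Hydrogenation over Pd on carbon from the convex face gives the saturated ketone F7 with C4 as S.
- Thermodynamic enolisation and triflation under the conditions of step 15 give the enol triflate F8.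
- Iron-catalysed methylation under the conditions of step 16 gives 24.

Further compounds
F1 | step 13 | (7S,8S)-1-iodo ring B enone 8,11-acetonide | O=C1C(I)=CC[C@H]2[C@@H](OC(C)(C)OC2(C)C)C1
F2 | step 13 | (7S,8S)-1-allyl ring B enone 8,11-acetonide | O=C1C(CC=C)=CC[C@H]2[C@@H](OC(C)(C)OC2(C)C)C1
F3 | step 13 | (7S,8S,10R)-10-acetoxy-1-allyl-10-methyl ring B 1(5)-ene 8,11-acetonide (acetoxy cis to O8) | C[C@]1(OC(C)=O)C(CC=C)=CC[C@H]2[C@@H](OC(C)(C)OC2(C)C)C1
F4 | step 13 | (5S,7S,8S)-1-allyl-5-isopropenyl-10-methyl ring B 1(10)-ene 8,11-acetonide | CC1=C(CC=C)[C@H](C(C)=C)C[C@H]2[C@@H](OC(C)(C)OC2(C)C)C1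
F5 | step 15 | (1S,5R,7S,8S,10R)-guai-3-ene-8,10,11-triol 8,11-acetonide (10-OH trans to H1) | C[C@]1(O)[C@H]2CC=C(C)[C@@H]2C[C@H]3[C@@H](OC(C)(C)OC3(C)C)C1
F6 | step 17 | (1R,5R,7S,8S)-tricyclic ketone, C1 epimer of 20 (cis-fused rings A and B) | O=C1[C@@H]2CC=C(C)[C@@H]2C[C@H]3[C@@H](OC(C)(C)OC3(C)C)C1
F7 | step 17 | cis-fused saturated C10 ketone with 4S methyl, 8,11-acetonide | O=C1[C@@H]2CC[C@H](C)[C@@H]2C[C@H]3[C@@H](OC(C)(C)OC3(C)C)C1
F8 | step 17 | (4S,5S,7S,8S)-C10 enol triflate with C1=C10, ring A saturated | FC(F)(F)S(=O)(=O)OC1=C2CC[C@H](C)[C@@H]2C[C@H]3[C@@H](OC(C)(C)OC3(C)C)C1
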